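**Retrosynthetic overview**

1. Ring numbering used below: C1 (CHOH) – C2 (bears heptenyl) = C3 (bears CH2OH) – C4 (CHOH) – C5 (CHOH) – C6 (CH with side chain). The acid comes from its ethyl ester and two silyl ethers; the side chain is grown from a C6 vinyl group through a temporary cis-fused γ-lactone spanning C6 and the C1 oxygen.
2. The cyclohexene is the only carbocycle. Bonds C3–C4 and C6–C1 are made together in a [3+3] union of a (Z)-β-iodo enal (C1–C2–C3) with an (S)-α-silyloxy aldehyde carrying a (Z)-allylboronate (C4–C5–C6).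
3. Enabling feature: the tetrasubstituted C2=C3 alkene is flanked by two secondary allylic carbinols (C1 and C4), so each new bond ends on a CH–OH carbon and can be a carbonyl addition. An alkenylchromium adds to the C4 aldehyde, then the allylboronate adds to the C1 aldehyde; the cis C1–OH/C6 and trans C5–OH/C6 pattern is what a (Z)-boronate chair delivers.
4. Fragments: the iodo enal from a butynediol mono-silyl ether by hydroxyl-directed anti-carbomagnesiation/iodination; the boronate from (S)-but-3-ene-1,2-diol by Z-selective cross metathesis.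
5. Ring order: cyclohexene (step 8), temporary γ-lactone (step 10), lactone opened (step 11).

Key step: step 8

Remark: the five starting materials are taken as commercial; the Z-selective metathesis catalyst is the commercially available cyclometalated ruthenium nitrato complex; TBS = tert-butyldimethylsilyl, pin = pinacolato.

**Step 1**
Reactants: 1 (E)-hept-1-en-1-ylboronic acid
Product: 2 (E)-1-iodohept-1-ene
Conditions: NaOH (aq), Et2O, 0 °C; then I2
Reagents that add atoms: iodine (II)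
Why: Halodeboronation (base then iodine) of an (E)-alkenylboronic acid swaps boron for iodine at the same carbon and should keep the E geometry.

**Step 2**
Reactants: 2 (E)-1-iodohept-1-ene; 3 4-[(tert-butyldimethylsilyl)oxy]but-2-yn-1-ol
Product: 6 (2Z)-4-[(tert-butyldimethylsilyl)oxy]-2-[(1E)-hept-1-en-1-yl]-3-iodobut-2-en-1-ol, via alkenyl Grignard reagent 4 (not isolated), via cyclic magnesium chelate 5 (not isolated)
Conditions: 2 (3 equiv), i-PrMgCl·LiCl, THF, 23 °C; then 3, CuI (10 mol%), THF/toluene, 65 °C; then I2, −40 → 23 °C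
Reagents that add atoms: iodine (II)
Why: Hydroxyl-directed anti-carbomagnesiation of the propargylic alkoxide (after stereoretentive iodine–magnesium exchange) should place heptenyl on the carbon next to the carbinol and magnesium on the distal carbon within a five-membered chelate, so iodinolysis gives the tetrasubstituted alkene with iodine cis to CH2OH.

**Step 3**
Reactants: 6 (2Z)-4-[(tert-butyldimethylsilyl)oxy]-2-[(1E)-hept-1-en-1-yl]-3-iodobut-2-en-1-ol
Product: 7 (2Z)-4-[(tert-butyldimethylsilyl)oxy]-2-[(1E)-hept-1-en-1-yl]-3-iodobut-2-enal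
Conditions: MnO2, CH2Cl2, 23 °C
Reagents that add atoms: none
Why: Allylic alcohol oxidation by MnO2 stops at the enal and tolerates the alkenyl iodide, the diene and the silyl ether.

**Step 4**
Reactants: 8 (S)-but-3-ene-1,2-diol
Product: 9 (S)-3,4-bis[(tert-butyldimethylsilyl)oxy]but-1-ene
Conditions: TBSCl, imidazole, DMF, 23 °C
Reagents that add atoms: tert-butyldimethylsilyl chloride (C[Si](C)(Cl)C(C)(C)C)
Why: Silyl ether formation (silyl chloride/imidazole) protects both hydroxyls without touching the stereocenter.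

**Step 5**
Reactants: 9 (S)-3,4-bis[(tert-butyldimethylsilyl)oxy]but-1-ene
Product: 10 (S)-2-[(tert-butyldimethylsilyl)oxy]but-3-en-1-ol
Conditions: HF·pyridine, pyridine, THF, 0 °C
Reagents that add atoms: none
Why: Kinetic desilylation by buffered HF·pyridine removes the less hindered primary silyl ether and should leave the secondary one in place.

**Step 6**
Reactants: 10 (S)-2-[(tert-butyldimethylsilyl)oxy]but-3-en-1-ol; 11 2-allyl-4,4,5,5-tetramethyl-1,3,2-dioxaborolane
Product: 12 (2S,3Z)-2-[(tert-butyldimethylsilyl)oxy]-5-(4,4,5,5-tetramethyl-1,3,2-dioxaborolan-2-yl)pent-3-en-1-ol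
Conditions: 11 (3 equiv), Ru(NO3)[κ2(C,C)-N-adamantyl-N′-mesitylimidazolin-2-ylidene](=CH-C6H4-2-OiPr) (5 mol%), THF, 35 °C, static vacuum
Reagents that add atoms: none
Why: Z-selective olefin cross metathesis between the terminal alkene and the allylboronic ester (ethene lost) should deliver the (Z)-γ-substituted allylboronate that a syn-selective allyl transfer needs.

**Step 7**
Reactants: 12 (2S,3Z)-2-[(tert-butyldimethylsilyl)oxy]-5-(4,4,5,5-tetramethyl-1,3,2-dioxaborolan-2-yl)pent-3-en-1-ol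
Product: 13 (2S,3Z)-2-[(tert-butyldimethylsilyl)oxy]-5-(4,4,5,5-tetramethyl-1,3,2-dioxaborolan-2-yl)pent-3-enal
Conditions: Dess–Martin periodinane, NaHCO3, CH2Cl2, 0 °C; used at once
Reagents that add atoms: none
Why: Dess–Martin oxidation under bicarbonate buffer gives the α-silyloxy aldehyde without epimerisation, and the boronate cannot add to its own aldehyde because that would need a three-membered transition state.

**Step 8**
Reactants: 7 (2Z)-4-[(tert-butyldimethylsilyl)oxy]-2-[(1E)-hept-1-en-1-yl]-3-iodobut-2-enal; 13 (2S,3Z)-2-[(tert-butyldimethylsilyl)oxy]-5-(4,4,5,5-tetramethyl-1,3,2-dioxaborolan-2-yl)pent-3-enal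
Product: 15 (1S,4R,5S,6R)-5-[(tert-butyldimethylsilyl)oxy]-3-{[(tert-butyldimethylsilyl)oxy]methyl}-6-ethenyl-2-[(1E)-hept-1-en-1-yl]cyclohex-2-ene-1,4-diol, via acyclic alkenylation adduct 14 (not isolated)
Conditions: 13 (1.3 equiv), CrCl2 (6 equiv), NiCl2 (2 mol%), DMF/THF, 0.01 M, 0 → 35 °C; aq. sodium potassium tartrate work-up
Reagents that add atoms: none
Why: Proposed new method: zerovalent nickel inserts into the C–I bond of 7 and transmetalation gives an alkenylchromium species (trivalent chromium) that adds to the more electrophilic α-silyloxy aldehyde of 13 (closest known type: Nozaki–Hiyama–Kishi alkenylation, forming C3–C4); the pinacol (Z)-allylboronate, expected to be inert in bimolecular mode at 0.01 M, then adds through its γ-carbon to the remaining enal carbonyl once both sit on one chain (closest known type: ring-closing carbonyl allylboration, forming C6–C1). The six-membered ring closes in 6-exo-trig mode through a bicyclic chair (Zimmerman–Traxler) transition state. C4 is set by Felkin–Anh addition anti to the C5 silyloxy group (4,5-anti, which is cis on the ring). C6 and C1 are set by the (Z)-boronate geometry, which puts the vinyl group equatorial and the forming C1–O bond pseudoaxial (cis to each other), while the C5 silyloxy group takes the equatorial site trans to the vinyl group. A(1,2) strain from the heptenyl and silyloxymethyl groups on the tetrasubstituted alkene reinforces the pseudoaxial C1–O and C4–O arrangement. The step needs chemoselectivity between two aldehydes and two carbon nucleophiles: the hindered conjugated aldehyde of 7 is a poor partner for the alkenylchromium, the boronate cannot reach its own aldehyde, and high dilution holds back bimolecular allylboration until the alkenylation has joined the fragments.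

**Step 9**
Reactants: 15 (1S,4R,5S,6R)-5-[(tert-butyldimethylsilyl)oxy]-3-{[(tert-butyldimethylsilyl)oxy]methyl}-6-ethenyl-2-[(1E)-hept-1-en-1-yl]cyclohex-2-ene-1,4-diol
Product: 16 (1S,4R,5S,6R)-5-[(tert-butyldimethylsilyl)oxy]-3-{[(tert-butyldimethylsilyl)oxy]methyl}-2-[(1E)-hept-1-en-1-yl]-6-(2-hydroxyethyl)cyclohex-2-ene-1,4-diol
Conditions: 9-BBN (4 equiv), THF, 0 → 23 °C; then NaOH, H2O2
Reagents that add atoms: hydrogen peroxide (OO)
Why: Hydroboration–oxidation with bulky 9-BBN should pick the monosubstituted vinyl group over the conjugated di- and tetrasubstituted alkenes and give the anti-Markovnikov primary alcohol.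

**Step 10**
Reactants: 16 (1S,4R,5S,6R)-5-[(tert-butyldimethylsilyl)oxy]-3-{[(tert-butyldimethylsilyl)oxy]methyl}-2-[(1E)-hept-1-en-1-yl]-6-(2-hydroxyethyl)cyclohex-2-ene-1,4-diol
Product: 17 (3aR,4S,5R,7aS)-4-[(tert-butyldimethylsilyl)oxy]-6-{[(tert-butyldimethylsilyl)oxy]methyl}-7-[(1E)-hept-1-en-1-yl]-5-hydroxy-3a,4,5,7a-tetrahydro-1-benzofuran-2(3H)-one
Conditions: TEMPO (20 mol%), PhI(OAc)2 (2.5 equiv), CH2Cl2, 23 °C
Reagents that add atoms: none
Why: Oxoammonium-mediated oxidative lactonisation (TEMPO/PhI(OAc)2) oxidises the primary alcohol selectively, the aldehyde is trapped by the cis C1 hydroxyl as a lactol and this is oxidised on to the cis-fused γ-lactone.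

**Step 11**
Reactants: 17 (3aR,4S,5R,7aS)-4-[(tert-butyldimethylsilyl)oxy]-6-{[(tert-butyldimethylsilyl)oxy]methyl}-7-[(1E)-hept-1-en-1-yl]-5-hydroxy-3a,4,5,7a-tetrahydro-1-benzofuran-2(3H)-one; 18 ethyl 2-(triphenyl-λ5-phosphanylidene)propanoate
Product: 20 ethyl (2E)-4-[(1R,2S,5R,6S)-6-[(tert-butyldimethylsilyl)oxy]-4-{[(tert-butyldimethylsilyl)oxy]methyl}-3-[(1E)-hept-1-en-1-yl]-2,5-dihydroxycyclohex-3-en-1-yl]-2-methylbut-2-enoate, via lactol 19 (not isolated)
Conditions: i-Bu2AlH, CH2Cl2, −78 °C; MeOH, aq. sodium potassium tartrate; crude lactol, then 18, toluene, 80 °C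
Reagents that add atoms: none
Why: Half-reduction of the lactone by i-Bu2AlH to the lactol followed by Wittig olefination of its open hydroxy-aldehyde form by the stabilised α-methyl ylide should give the (E)-trisubstituted enoate and free the C1 hydroxyl.

**Step 12**
Reactants: 20 ethyl (2E)-4-[(1R,2S,5R,6S)-6-[(tert-butyldimethylsilyl)oxy]-4-{[(tert-butyldimethylsilyl)oxy]methyl}-3-[(1E)-hept-1-en-1-yl]-2,5-dihydroxycyclohex-3-en-1-yl]-2-methylbut-2-enoate
Product: 21 ethyl (2E)-4-[(1R,2S,5R,6S)-3-[(1E)-hept-1-en-1-yl]-2,5,6-trihydroxy-4-(hydroxymethyl)cyclohex-3-en-1-yl]-2-methylbut-2-enoate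
Conditions: Bu4NF, THF, 0 → 40 °C
Reagents that add atoms: none
Why: Fluoride-induced desilylation removes both silyl ethers and leaves the ester, the diene and the allylic alcohols unchanged.

**Step 13**
Reactants: 21 ethyl (2E)-4-[(1R,2S,5R,6S)-3-[(1E)-hept-1-en-1-yl]-2,5,6-trihydroxy-4-(hydroxymethyl)cyclohex-3-en-1-yl]-2-methylbut-2-enoate
Product: 22 pestallic acid P, (2E)-4-[(1R,2S,5R,6S)-3-[(1E)-hept-1-en-1-yl]-2,5,6-trihydroxy-4-(hydroxymethyl)cyclohex-3-en-1-yl]-2-methylbut-2-enoic acid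
Conditions: LiOH, THF/MeOH/H2O, 23 °C; then aq. HCl to pH 4
Reagents that add atoms: lithium hydroxide ([Li+].[OH-])
Why: Saponification by LiOH then mild acidification gives the acid, and no stereocenter is α to the carbonyl so none can epimerise.

**Compound list**

1 | (E)-hept-1-en-1-ylboronic acid | CCCCC/C=C/B(O)O | starting material
2 | (E)-1-iodohept-1-ene | CCCCC/C=C/I | intermediate
3 | 4-[(tert-butyldimethylsilyl)oxy]but-2-yn-1-ol | OCC#CCO[Si](C)(C)C(C)(C)C | starting material
4 | (E)-hept-1-en-1-ylmagnesium chloride (LiCl complex) | CCCCC/C=C/[Mg]Cl | intermediate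
5 | cyclic magnesium chelate, 4-{[(tert-butyldimethylsilyl)oxy]methyl}-3-[(1E)-hept-1-en-1-yl]-2,5-dihydro-1,2-oxamagnesole | CCCCC/C=C/C1=C(CO[Si](C)(C)C(C)(C)C)[Mg]OC1 | intermediate
6 | (2Z)-4-[(tert-butyldimethylsilyl)oxy]-2-[(1E)-hept-1-en-1-yl]-3-iodobut-2-en-1-ol | OC/C(/C=C/CCCCC)=C(\I)CO[Si](C)(C)C(C)(C)C | intermediate
7 | (2Z)-4-[(tert-butyldimethylsilyl)oxy]-2-[(1E)-hept-1-en-1-yl]-3-iodobut-2-enal | O=C/C(/C=C/CCCCC)=C(\I)CO[Si](C)(C)C(C)(C)C | intermediate
8 | (S)-but-3-ene-1,2-diol | C=C[C@H](O)CO | starting material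
9 | (S)-3,4-bis[(tert-butyldimethylsilyl)oxy]but-1-ene | C=C[C@H](O[Si](C)(C)C(C)(C)C)CO[Si](C)(C)C(C)(C)C | intermediate
10 | (S)-2-[(tert-butyldimethylsilyl)oxy]but-3-en-1-ol | C=C[C@H](O[Si](C)(C)C(C)(C)C)CO | intermediate
11 | 2-allyl-4,4,5,5-tetramethyl-1,3,2-dioxaborolane | C=CCB1OC(C)(C)C(C)(C)O1 | starting material
12 | (2S,3Z)-2-[(tert-butyldimethylsilyl)oxy]-5-(4,4,5,5-tetramethyl-1,3,2-dioxaborolan-2-yl)pent-3-en-1-ol | OC[C@@H](O[Si](C)(C)C(C)(C)C)/C=C\CB1OC(C)(C)C(C)(C)O1 | intermediate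
13 | (2S,3Z)-2-[(tert-butyldimethylsilyl)oxy]-5-(4,4,5,5-tetramethyl-1,3,2-dioxaborolan-2-yl)pent-3-enal | O=C[C@@H](O[Si](C)(C)C(C)(C)C)/C=C\CB1OC(C)(C)C(C)(C)O1 | intermediate
14 | acyclic alkenylation adduct, drawn as the free alcohol of its chromium alkoxide: (2Z,4R,5S,6Z)-5-[(tert-butyldimethylsilyl)oxy]-3-{[(tert-butyldimethylsilyl)oxy]methyl}-2-[(1E)-hept-1-en-1-yl]-4-hydroxy-8-(4,4,5,5-tetramethyl-1,3,2-dioxaborolan-2-yl)octa-2,6-dienal | CCCCC/C=C/C(/C=O)=C(\CO[Si](C)(C)C(C)(C)C)[C@@H](O)[C@@H](O[Si](C)(C)C(C)(C)C)/C=C\CB1OC(C)(C)C(C)(C)O1 | intermediate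
15 | (1S,4R,5S,6R)-5-[(tert-butyldimethylsilyl)oxy]-3-{[(tert-butyldimethylsilyl)oxy]methyl}-6-ethenyl-2-[(1E)-hept-1-en-1-yl]cyclohex-2-ene-1,4-diol | CCCCC/C=C/C1=C(CO[Si](C)(C)C(C)(C)C)[C@@H](O)[C@@H](O[Si](C)(C)C(C)(C)C)[C@H](C=C)[C@@H]1O | intermediate
16 | (1S,4R,5S,6R)-5-[(tert-butyldimethylsilyl)oxy]-3-{[(tert-butyldimethylsilyl)oxy]methyl}-2-[(1E)-hept-1-en-1-yl]-6-(2-hydroxyethyl)cyclohex-2-ene-1,4-diol | CCCCC/C=C/C1=C(CO[Si](C)(C)C(C)(C)C)[C@@H](O)[C@@H](O[Si](C)(C)C(C)(C)C)[C@H](CCO)[C@@H]1O | intermediate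
17 | (3aR,4S,5R,7aS)-4-[(tert-butyldimethylsilyl)oxy]-6-{[(tert-butyldimethylsilyl)oxy]methyl}-7-[(1E)-hept-1-en-1-yl]-5-hydroxy-3a,4,5,7a-tetrahydro-1-benzofuran-2(3H)-one | CCCCC/C=C/C1=C(CO[Si](C)(C)C(C)(C)C)[C@@H](O)[C@@H](O[Si](C)(C)C(C)(C)C)[C@H](CC(=O)O2)[C@@H]12 | intermediate
18 | ethyl 2-(triphenyl-λ5-phosphanylidene)propanoate | CCOC(=O)C(C)=P(c1ccccc1)(c1ccccc1)c1ccccc1 | starting material
19 | lactol of 17 (2-hydroxy, anomeric mixture) | CCCCC/C=C/C1=C(CO[Si](C)(C)C(C)(C)C)[C@@H](O)[C@@H](O[Si](C)(C)C(C)(C)C)[C@H](CC(O)O2)[C@@H]12 | intermediate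
20 | ethyl (2E)-4-[(1R,2S,5R,6S)-6-[(tert-butyldimethylsilyl)oxy]-4-{[(tert-butyldimethylsilyl)oxy]methyl}-3-[(1E)-hept-1-en-1-yl]-2,5-dihydroxycyclohex-3-en-1-yl]-2-methylbut-2-enoate | CCCCC/C=C/C1=C(CO[Si](C)(C)C(C)(C)C)[C@@H](O)[C@@H](O[Si](C)(C)C(C)(C)C)[C@H](C/C=C(\C)C(=O)OCC)[C@@H]1O | intermediate
21 | ethyl (2E)-4-[(1R,2S,5R,6S)-3-[(1E)-hept-1-en-1-yl]-2,5,6-trihydroxy-4-(hydroxymethyl)cyclohex-3-en-1-yl]-2-methylbut-2-enoate | CCCCC/C=C/C1=C(CO)[C@@H](O)[C@@H](O)[C@H](C/C=C(\C)C(=O)OCC)[C@@H]1O | intermediate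
22 | pestallic acid P, (2E)-4-[(1R,2S,5R,6S)-3-[(1E)-hept-1-en-1-yl]-2,5,6-trihydroxy-4-(hydroxymethyl)cyclohex-3-en-1-yl]-2-methylbut-2-enoic acid | CCCCC/C=C/C1=C(CO)[C@@H](O)[C@@H](O)[C@H](C/C=C(\C)C(=O)O)[C@@H]1O | target

**Summary**

Total step count: 13. Longest linear sequence: 10 steps (steps 4 to 13, from 8).

Steps most likely to fail:

1. Step 8. The alkenylchromium may add to the aldehyde of a second molecule of 7, bimolecular allylboration may run ahead of the alkenylation, or the ring closure may show poor facial selectivity. Fallback, setting out from 6 and 13: an intermolecular Nozaki–Hiyama–Kishi coupling of the alcohol 6 (no aldehyde on the iodide partner) with 13 (CrCl2, cat. NiCl2, DMF) should give the acyclic diol boronate F1. MnO2 then oxidises only the primary dienylic alcohol, and the aldehyde so formed (intermediate 14) should undergo the known ring-closing allylboration on standing, coming back to the route at 15.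

2. Step 6. Conversion may be low, or Z selectivity may erode, because the alkene is branched at the allylic carbon. Fallback, setting out from 9: ozonolysis (O3, then Me2S) should give (R)-2,3-bis(silyloxy)propanal F2. Stork–Zhao olefination ((iodomethyl)triphenylphosphonium iodide, NaN(SiMe3)2) should give the (Z)-alkenyl iodide F3. Negishi coupling with IZnCH2B(pin) under Pd(PPh3)4 should give the (Z)-allylboronate F4. Cleavage of the primary silyl ether with PPTS in MeOH comes back to the route at 12.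

3. Step 2. The carbometalation may be slow, or the heptenyl Grignard reagent may lose its E geometry during heating. Fallback, setting out from 3: the same directed carbomagnesiation with vinylmagnesium chloride, then iodine, should give the 2-vinyl iodo dienol F5. Cross metathesis of its terminal vinyl group with hept-1-ene (second-generation Grubbs catalyst) should install the (E)-heptenyl chain and come back to the route at 6.

**Further compounds**

F1 | step 8 | (2Z,4R,5S,6Z)-5-[(tert-butyldimethylsilyl)oxy]-3-{[(tert-butyldimethylsilyl)oxy]methyl}-2-[(1E)-hept-1-en-1-yl]-8-(4,4,5,5-tetramethyl-1,3,2-dioxaborolan-2-yl)octa-2,6-diene-1,4-diol | CCCCC/C=C/C(/CO)=C(\CO[Si](C)(C)C(C)(C)C)[C@@H](O)[C@@H](O[Si](C)(C)C(C)(C)C)/C=C\CB1OC(C)(C)C(C)(C)O1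
F2 | step 6 | (R)-2,3-bis[(tert-butyldimethylsilyl)oxy]propanal | O=C[C@H](O[Si](C)(C)C(C)(C)C)CO[Si](C)(C)C(C)(C)C
F3 | step 6 | (1Z,3S)-3,4-bis[(tert-butyldimethylsilyl)oxy]-1-iodobut-1-ene | I/C=C\[C@H](O[Si](C)(C)C(C)(C)C)CO[Si](C)(C)C(C)(C)C
F4 | step 6 | 2-[(2Z,4S)-4,5-bis[(tert-butyldimethylsilyl)oxy]pent-2-en-1-yl]-4,4,5,5-tetramethyl-1,3,2-dioxaborolane | CC1(C)OB(C/C=C\[C@H](O[Si](C)(C)C(C)(C)C)CO[Si](C)(C)C(C)(C)C)OC1(C)C
F5 | step 2 | (2Z)-4-[(tert-butyldimethylsilyl)oxy]-2-ethenyl-3-iodobut-2-en-1-ol | OC/C(C=C)=C(\I)CO[Si](C)(C)C(C)(C)C
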